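Remark on the chemistry: the target SMILES contains no stereocentre, no stereogenic double bond and no axis, so "single enantiomer" is taken to mean the one achiral compound as drawn, and no step has to control configuration. Compounds 1 and 6 are assumed to be catalogue chemicals.

## Structural features

The target is a flavone. A benzo ring A (C4a, C5–C8, C8a) is fused through C4a–C8a to a γ-pyranone ring C (O1, C2, C3, C4=O), and C2 carries an aryl ring B (C1'–C6') with OH on C3' and OMe on C4'. Ring A is hexasubstituted: OMe on C5, C6, C7 and C8, the ring oxygen O1 on C8a and the ketone carbon C4 on C4a, so no C–H remains on it. There is no stereocentre; the problem is one of regiochemistry and oxidation pattern. Fragile points are the 5-OMe group peri to the C4 carbonyl (cleaved by Lewis acids through chelation), the electron-rich penta-oxygenated ring A (oxidised to quinones), the reducible C2=C3 enone, and the single free phenol at C3', which must stay distinguishable from five methyl ethers. The real difficulty is to attach the acyl carbon C4 to the fully substituted ring A between the C5-OMe carbon and the O1-bearing C8a, and to close ring C there without disturbing the methyl ethers. The key step exploits the fact that C4 is a lone carbon at the oxidation level of carbon monoxide. It sits between an arene carbon (C4a) and a C3=C2 unit at the alkyne oxidation level, with O1 already ortho on C8a. Ring C can therefore be assembled from an o-iodophenol, CO and an aryl acetylene in one operation.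

## Logic of the disconnections

**12 ⇒ 11.** The O–H of C3' is traced back to an O–CH2Ph bond. The cut is made there because the one phenol among five methyl ethers needs a mask that is chemically distinct from methyl throughout the route. The skeleton is unchanged. The demand on the forward step is a cleavage that spares the C2=C3 bond and every O–CH3 bond, which points to neutral hydrogenolysis.

**11 ⇒ 5 + 8 + CO (key disconnection).** Three bonds of ring C are cut: C4a–C4, C4–C3 and O1–C2. C4 becomes carbon monoxide, C3=C2 with ring B becomes 8, and ring A with O1 becomes 5. In one sentence: ring C is made by a three-component carbonylative alkynylation–cyclisation of 5, CO and 8, whereas the default plan condenses an acetophenone with a benzaldehyde. The gain is the loss of the whole heterocycle and the separation of the two arenes. No acyl group has to be forced onto ring A by electrophilic substitution under Lewis acid, and ring C arrives at the flavone oxidation level. The forward step passes through 9 and 10. It must insert CO before alkynylation and must close the six-membered ring and not the five-membered one.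

**5 ⇒ 4.** The C–I bond on the carbon that becomes C4a is cut. 4 has a single aromatic C–H, ortho to the hydroxyl, so the position is unambiguous. The demand is an iodination mild enough not to oxidise the very electron-rich phenol.

**4 ⇒ 1.** The aryl C–O bond of the phenol (the future O1–C8a bond) is cut. 1 is symmetrical with two equivalent C–H positions, each ortho to a methoxy group, so directed metalation gives one aryl anion (2). Borylation to 3 and oxidation then install oxygen at that carbon. The demand is clean monometalation.

**8 ⇒ 6.** The C≡C bond is cut between the future C2 (the aldehyde carbon of 6) and the future C3 (a one-carbon reagent), through 7. This ties ring B, with its 3'/4' oxygen pattern already differentiated, to a catalogue aldehyde. The demand is a homologation mild enough for the benzyl ether.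

## Other disconnections considered

Alternative 1: (the first that comes to mind) Cut O1–C2 and the C2–C3 bond as an aldol C=C. Acylation of 4 would give 2'-hydroxy-3',4',5',6'-tetramethoxyacetophenone A1. Claisen–Schmidt condensation of A1 with 6 would give chalcone A2, and the forward key step would be the oxidative cyclisation of A2 (I2/DMSO) to 11. The ground for not choosing it is mechanistic. C4 must be attached to the penta-oxygenated ring by Friedel–Crafts or Fries chemistry under a strong Lewis acid, and the methoxy group ortho to the new ketone is then exposed to chelation-driven demethylation. Ring C is also formed one oxidation level too low and needs a separate oxidative event on an oxidation-prone ring. The chosen plan introduces C4 under neutral to basic palladium conditions, at the correct oxidation level, in the same number of steps. This plan is kept only as a fallback.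

Alternative 2: Cut the C2–C1' bond. 5,6,7,8-Tetramethoxychromone A3 would be arylated at C2 with [3-(benzyloxy)-4-methoxyphenyl]boronic acid A4 by a Pd(II)-catalysed oxidative conjugate arylation–dehydrogenation. A3 is not simpler than the target in the respect that matters: it still holds the hexasubstituted ring A with C4 attached, and would itself be made from A1 plus a one-carbon unit. The Lewis-acid acylation problem is therefore inherited and steps are added. The arylation can also stop at the flavanone level, and C2 versus C3 selectivity would have to be secured.

Alternative 3: Cut C4a–C5 and C8–C8a and build ring A de novo. A 5-metalated pyranone from 5-bromo-2-[3-(benzyloxy)-4-methoxyphenyl]-4H-pyran-4-one A5 would add to dimethyl squarate to give hydroxycyclobutenone A6. Thermal 4π ring opening to a vinylketene and 6π closure onto the pyranone C5=C6 bond would give the 5,8-dihydroxy-6,7-dimethoxyflavone A7, and double O-methylation would lead to 11. The idea is attractive because squarate delivers C5–C8 with all four oxygens. It is not chosen for three reasons. Metalation of A5 at a carbon α to the ketone of a Michael-accepting pyranone is doubtful. The hydroquinone A7 is air-sensitive and its chelated 5-OH is sluggish to methylate. The sequence (synthesis of A5, addition, thermolysis, methylation, deprotection) is clearly longer than the chosen one.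

Key step: step 4

## Route

Step 1
Reactants: 1 1,2,3,4-tetramethoxybenzene
Product: 4 2,3,4,5-tetramethoxyphenol, via aryllithium 2 (not isolated), via lithium aryltrimethoxyborate 3 (not isolated)
Conditions: n-BuLi (1.2 equiv), TMEDA (1.2 equiv), THF, 0 °C → rt; B(OMe)3 (1.5 equiv), −78 °C → rt; then AcOH, 30% aq. H2O2, 0 °C → rt
Reagents that add atoms: hydrogen peroxide, OO (the phenol oxygen of 4); n-butyllithium, [Li]CCCC, and trimethyl borate, COB(OC)OC, leave atoms only in the intermediates 2 and 3
Why: Directed ortho-metalation next to a methoxy group (the two ring C–H of 1 are equivalent, so one monolithio species 2 should form), borylation to the ate complex 3, and oxidative C–B to C–O conversion by 1,2-aryl migration from boron to oxygen. The oxygen should enter exactly at the metalated carbon, and the acidic peroxide conditions limit over-oxidation of the electron-rich phenol.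

Step 2
Reactants: 4 2,3,4,5-tetramethoxyphenol
Product: 5 6-iodo-2,3,4,5-tetramethoxyphenol
Conditions: NIS (1.05 equiv), MeCN, −20 → 0 °C, dark
Reagents that add atoms: N-iodosuccinimide, O=C1CCC(=O)N1I
Why: Electrophilic aromatic iodination at the only unsubstituted ring carbon, which is ortho to the hydroxyl and strongly activated. Low temperature, exclusion of light and the absence of acid should keep substitution ahead of oxidation of the phenol.

Step 3
Reactants: 6 3-(benzyloxy)-4-methoxybenzaldehyde
Product: 8 2-(benzyloxy)-4-ethynyl-1-methoxybenzene, via diazoalkene 7 (not isolated)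
Conditions: dimethyl (1-diazo-2-oxopropyl)phosphonate (1.3 equiv), K2CO3 (2 equiv), MeOH, 0 °C → rt
Reagents that add atoms: dimethyl (1-diazo-2-oxopropyl)phosphonate (Ohira–Bestmann reagent), CC(=O)C(=[N+]=[N-])P(=O)(OC)OC
Why: Seyferth–Gilbert homologation in the Ohira–Bestmann variant: methanolysis of the acetyl group frees the diazomethylphosphonate anion, a Horner–Wadsworth–Emmons-type olefination of the non-enolisable aldehyde gives 7, and loss of N2 with a 1,2-hydrogen shift should give the terminal alkyne. The mild carbonate base leaves the benzyl and methyl ethers untouched.

Step 4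
Reactants: 5 6-iodo-2,3,4,5-tetramethoxyphenol; 8 2-(benzyloxy)-4-ethynyl-1-methoxybenzene (1.5 equiv)
Product: 11 2-[3-(benzyloxy)-4-methoxyphenyl]-5,6,7,8-tetramethoxy-4H-chromen-4-one, via ynone 9 (not isolated), via enaminone 10 (not isolated)
Conditions: PdCl2(dppf) (5 mol %), CO (10 bar), Et2NH (solvent), 100 °C, autoclave, copper-free
Reagents that add atoms: carbon monoxide, [C-]#[O+]
Why: Pd(0) inserts into the C–I bond of 5 and CO inserts to give an aroyl-palladium(II) species; amine-assisted, copper-free transfer of the acetylide of 8 and reductive elimination then form C4a–C4 and C4–C3 and give ynone 9. Et2NH adds to C2 of 9 (aza-Michael) to give the push-pull enaminone 10, and the ortho phenol oxygen displaces the amine at that same carbon by addition–elimination, forming O1–C2 and releasing Et2NH. The closest known reaction type is the palladium-catalysed carbonylative Sonogashira annulation of o-iodophenols with terminal acetylenes in a secondary amine, a known flavone synthesis. Ring C, the only ring closed, closes in a 6-endo-trig mode on 10 (formally 6-endo-dig on 9); since the iminium-like C2 of 10 is its only electrophilic carbon, the 5-exo closure at C3 that would lead to an aurone has no pathway. No stereocentre is formed. CO insertion must outrun direct alkynylation (which would end in a benzofuran), and this should be secured by the electron-rich aryl–palladium bond, which undergoes migratory insertion quickly, by the CO pressure and by the absence of copper. Acetylide transfer must outrun capture of the aroyl-palladium by the amine or a phenol, and the two ortho substituents (OH and OMe) should help by shielding the acyl carbon from the bulky secondary amine while the slim acetylide enters at the metal. Regiochemistry is fixed by the substrate: iodine marks C4a, the neighbouring OH becomes O1, and the benzyl and methyl ethers are inert to these neutral to basic conditions.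

Step 5
Reactants: 11 2-[3-(benzyloxy)-4-methoxyphenyl]-5,6,7,8-tetramethoxy-4H-chromen-4-one
Product: 12 3'-demethylnobiletin, 2-(3-hydroxy-4-methoxyphenyl)-5,6,7,8-tetramethoxy-4H-chromen-4-one
Conditions: H2 (1 atm), 10% Pd/C, EtOAc–MeOH, rt, stopped after uptake of 1 equiv H2
Reagents that add atoms: none
Why: Catalytic hydrogenolysis of the benzylic C–O bond. Aryl methyl ethers are inert, and the C2=C3 bond of a flavone (a vinylogous ester conjugated to two arenes) should be reduced much more slowly than an aryl benzyl ether is cleaved at 1 atm and room temperature.

## Compound list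

1 | 1,2,3,4-tetramethoxybenzene | COc1ccc(OC)c(OC)c1OC | starting material
2 | (2,3,4,5-tetramethoxyphenyl)lithium | [Li]c1cc(OC)c(OC)c(OC)c1OC | intermediate (not isolated)
3 | lithium trimethoxy(2,3,4,5-tetramethoxyphenyl)borate | [Li+].CO[B-](OC)(OC)c1cc(OC)c(OC)c(OC)c1OC | intermediate (not isolated)
4 | 2,3,4,5-tetramethoxyphenol | COc1cc(O)c(OC)c(OC)c1OC | intermediate
5 | 6-iodo-2,3,4,5-tetramethoxyphenol | COc1c(I)c(O)c(OC)c(OC)c1OC | intermediate
6 | 3-(benzyloxy)-4-methoxybenzaldehyde | COc1ccc(C=O)cc1OCc1ccccc1 | starting material
7 | 2-(benzyloxy)-4-(2-diazoethenyl)-1-methoxybenzene | COc1ccc(C=C=[N+]=[N-])cc1OCc1ccccc1 | intermediate (not isolated)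
8 | 2-(benzyloxy)-4-ethynyl-1-methoxybenzene | C#Cc1ccc(OC)c(OCc2ccccc2)c1 | intermediate
9 | 3-[3-(benzyloxy)-4-methoxyphenyl]-1-(2-hydroxy-3,4,5,6-tetramethoxyphenyl)prop-2-yn-1-one | COc1ccc(C#CC(=O)c2c(O)c(OC)c(OC)c(OC)c2OC)cc1OCc1ccccc1 | intermediate (not isolated)
10 | (E)-3-[3-(benzyloxy)-4-methoxyphenyl]-3-(diethylamino)-1-(2-hydroxy-3,4,5,6-tetramethoxyphenyl)prop-2-en-1-one (push-pull alkene, geometry labile and without consequence) | CCN(CC)/C(=C/C(=O)c1c(O)c(OC)c(OC)c(OC)c1OC)c1ccc(OC)c(OCc2ccccc2)c1 | intermediate (not isolated)
11 | 2-[3-(benzyloxy)-4-methoxyphenyl]-5,6,7,8-tetramethoxy-4H-chromen-4-one | COc1ccc(-c2cc(=O)c3c(OC)c(OC)c(OC)c(OC)c3o2)cc1OCc1ccccc1 | intermediate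
12 | 3'-demethylnobiletin, 2-(3-hydroxy-4-methoxyphenyl)-5,6,7,8-tetramethoxy-4H-chromen-4-one | COc1ccc(-c2cc(=O)c3c(OC)c(OC)c(OC)c(OC)c3o2)cc1O | target

## Step count and risk

Total step count: 5. Longest linear sequence: 4 steps (1 → 4 → 5 → 11 → 12, steps 1, 2, 4 and 5); the second branch (6 → 8, step 3) joins at step 4.

Least certain steps:

**Step 4 (key step).** The aroyl-palladium intermediate is flanked by two ortho substituents, so acetylide transfer may be slow. Capture by diethylamine (aminocarbonylation to an amide) or by a phenol oxygen may then compete. Direct, non-carbonylative alkynylation followed by 5-endo closure to a benzofuran is a second loss channel, and oxidative addition into the electron-rich, doubly ortho-substituted iodide may be sluggish. Fallback (sets out from 4 and 6, returns at 11): 4 would be C-acetylated ortho to the hydroxyl (Ac2O, BF3·OEt2, Friedel–Crafts/Fries) to 2'-hydroxy-3',4',5',6'-tetramethoxyacetophenone F1 (the same compound as A1). Claisen–Schmidt condensation of F1 with 6 (KOH, EtOH) would give (E)-3-[3-(benzyloxy)-4-methoxyphenyl]-1-(2-hydroxy-3,4,5,6-tetramethoxyphenyl)prop-2-en-1-one F2 (the same compound as A2). Oxidative cyclisation of F2 (cat. I2, DMSO, 120 °C) would give 11.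

**Step 2.** Electron transfer from the very electron-rich phenol to the iodonium source, or ipso attack para to the hydroxyl, may lead to oxidative demethylation to a methoxy-p-benzoquinone in place of ring iodination. Fallback (sets out from 4, returns at 5): 4 would be protected as 1-(methoxymethoxy)-2,3,4,5-tetramethoxybenzene F3 (MOMCl, i-Pr2NEt). Directed ortho-lithiation at the only ring C–H (n-BuLi, THF) and an I2 quench would give 1-iodo-2-(methoxymethoxy)-3,4,5,6-tetramethoxybenzene F4. Acidic methanolysis (HCl, MeOH) would release 5 without the free phenol ever meeting an electrophilic iodine source.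

**Step 1.** Metalation may be incomplete or run on to the dilithio species, and the product phenol may be over-oxidised by excess peroxide during the C–B oxidation. Fallback (sets out from 1, returns at 4): Vilsmeier–Haack formylation of 1 (POCl3, DMF) would give 2,3,4,5-tetramethoxybenzaldehyde F5. Baeyer–Villiger oxidation (mCPBA, CH2Cl2) would give 2,3,4,5-tetramethoxyphenyl formate F6, and methanolysis (K2CO3, MeOH) would give 4.

**Step 5.** Saturation of the C2=C3 bond may compete with benzyl cleavage, or the catalyst may be slowed by traces of iodide or amine carried over from step 4, so that forcing conditions become necessary. Fallback (sets out from 11, returns at 12): the hydrogenation would be run until all benzyl ether is cleaved, accepting over-reduction, so that the crude product contains racemic 2-(3-hydroxy-4-methoxyphenyl)-5,6,7,8-tetramethoxychroman-4-one F7 beside 12. The mixture would then be dehydrogenated (cat. I2, DMSO, 120 °C, the standard flavanone-to-flavone oxidation), which converts F7 into 12 and leaves 12 unchanged.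

## Further compounds

F1 | step 4 | 2'-hydroxy-3',4',5',6'-tetramethoxyacetophenone | CC(=O)c1c(O)c(OC)c(OC)c(OC)c1OC
F2 | step 4 | (E)-3-[3-(benzyloxy)-4-methoxyphenyl]-1-(2-hydroxy-3,4,5,6-tetramethoxyphenyl)prop-2-en-1-one | COc1ccc(/C=C/C(=O)c2c(O)c(OC)c(OC)c(OC)c2OC)cc1OCc1ccccc1
F3 | step 2 | 1-(methoxymethoxy)-2,3,4,5-tetramethoxybenzene | COCOc1cc(OC)c(OC)c(OC)c1OC
F4 | step 2 | 1-iodo-2-(methoxymethoxy)-3,4,5,6-tetramethoxybenzene | COCOc1c(I)c(OC)c(OC)c(OC)c1OC
F5 | step 1 | 2,3,4,5-tetramethoxybenzaldehyde | COc1cc(C=O)c(OC)c(OC)c1OC
F6 | step 1 | 2,3,4,5-tetramethoxyphenyl formate | COc1cc(OC=O)c(OC)c(OC)c1OC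
F7 | step 5 | 2-(3-hydroxy-4-methoxyphenyl)-5,6,7,8-tetramethoxychroman-4-one (racemic) | COc1ccc(C2CC(=O)c3c(OC)c(OC)c(OC)c(OC)c3O2)cc1O
A1 | alternative 1 | 2'-hydroxy-3',4',5',6'-tetramethoxyacetophenone | CC(=O)c1c(O)c(OC)c(OC)c(OC)c1OC
A2 | alternative 1 | (E)-3-[3-(benzyloxy)-4-methoxyphenyl]-1-(2-hydroxy-3,4,5,6-tetramethoxyphenyl)prop-2-en-1-one | COc1ccc(/C=C/C(=O)c2c(O)c(OC)c(OC)c(OC)c2OC)cc1OCc1ccccc1
A3 | alternative 2 | 5,6,7,8-tetramethoxy-4H-chromen-4-one | O=c1ccoc2c(OC)c(OC)c(OC)c(OC)c12
A4 | alternative 2 | [3-(benzyloxy)-4-methoxyphenyl]boronic acid | COc1ccc(B(O)O)cc1OCc1ccccc1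
A5 | alternative 3 | 2-[3-(benzyloxy)-4-methoxyphenyl]-5-bromo-4H-pyran-4-one | COc1ccc(-c2cc(=O)c(Br)co2)cc1OCc1ccccc1
A6 | alternative 3 | 4-{6-[3-(benzyloxy)-4-methoxyphenyl]-4-oxo-4H-pyran-3-yl}-4-hydroxy-2,3-dimethoxycyclobut-2-en-1-one (racemic) | COC1=C(OC)C(O)(c2coc(-c3ccc(OC)c(OCc4ccccc4)c3)cc2=O)C1=O
A7 | alternative 3 | 2-[3-(benzyloxy)-4-methoxyphenyl]-5,8-dihydroxy-6,7-dimethoxy-4H-chromen-4-one | COc1ccc(-c2cc(=O)c3c(O)c(OC)c(OC)c(O)c3o2)cc1OCc1ccccc1
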